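**Plan**

1. Flavanone numbering is used: ring A is the benzo ring, ring B the 4-hydroxyphenyl group, ring C the pyranone O1–C2–C3–C4–C4a–C8a; the piperidine carbon on ring A is C2'. Retrosynthetic cuts, in order: the three O–benzyl bonds; then ring C is contracted by joining C2 to C4, so that C2–H becomes the C2–C4 bond of a cyclopropanol with C3 as its third carbon; then both bonds of C3 (a CH2 transferred to the C2=C4 bond of a 2-aryl-3-siloxybenzofuran); then C4–C4a (intramolecular acylation) and O1–C2 (aryl ether); last the piperidine bonds N–C6' and C2'–C3'.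
2. Forward order: ring A aldehyde → piperidine ring (sulfinimine, Grignard addition, N-alkylation) → phenol O-alkylation and Friedel–Crafts closure to the benzofuran → cyclopropane → ring enlargement to ring C → debenzylation.
3. Enabling feature: in ring C the C4 carbonyl and C2 (which carries O1 and ring B) are 1,3-related through the C3 methylene, a ketone homoenolate relationship. Ring C is therefore a furan ring O1–C2–C4–C4a–C8a with C3 bridging C2 and C4, and the precursor is a flat 2-arylbenzofuran-3-ol that is dearomatized on the way.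
4. The phenol used is symmetric (O1 para to the piperidine-bearing carbon, two equivalent ortho positions), so the 6- versus 8-substitution pattern is fixed without a selectivity question.
5. Stereochemistry: C2' (R) from (S)-tert-butanesulfinamide in the Grignard addition; C2 (S) from face-selective CH2 transfer to the benzofuran by a chiral zinc carbenoid, relayed with inversion in the ring-opening protonation.

Key step: step 13

Assumption: N-Boc-Val-Pro-OMe is used as the enantiomer that delivers the bound zinc carbenoid to the face of the benzofuran C2=C3 bond that leads to the (1aR,6bR) adduct.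

**Route**

Step 1
Reactants: 1 2,4,6-trihydroxybenzaldehyde
Product: 2 2,6-dihydroxy-4-(methoxymethoxy)benzaldehyde
Conditions: MOMCl (1.0 equiv), K2CO3, acetone, 0 °C → rt
Reagents that add atoms: chloromethyl methyl ether, COCCl
Why: Williamson-type O-alkylation; the 4-hydroxyl is the most acidic and the only one not hydrogen-bonded to the formyl group, so one equivalent of MOMCl should mark the oxygen that later becomes O1.

Step 2
Reactants: 2 2,6-dihydroxy-4-(methoxymethoxy)benzaldehyde
Product: 3 2,6-bis(benzyloxy)-4-(methoxymethoxy)benzaldehyde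
Conditions: BnBr (2.4 equiv), K2CO3, DMF, 60 °C
Reagents that add atoms: benzyl bromide, BrCc1ccccc1
Why: Williamson ether synthesis on the two chelated ortho hydroxyls under forcing carbonate conditions; the benzyl ethers are meant to last until the final step.

Step 3
Reactants: 3 2,6-bis(benzyloxy)-4-(methoxymethoxy)benzaldehyde, 4 (S)-2-methylpropane-2-sulfinamide
Product: 5 (S)-N-[(E)-[2,6-bis(benzyloxy)-4-(methoxymethoxy)phenyl]methylidene]-2-methylpropane-2-sulfinamide
Conditions: Ti(OEt)4 (2 equiv), THF, 65 °C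
Reagents that add atoms: none
Why: Condensation of the aldehyde with tert-butanesulfinamide, Ti(OEt)4 serving as Lewis acid and water scavenger, should give the E N-sulfinyl aldimine.

Step 4
Reactants: 5 (S)-N-[(E)-[2,6-bis(benzyloxy)-4-(methoxymethoxy)phenyl]methylidene]-2-methylpropane-2-sulfinamide, 6 1-bromo-4-chlorobutane
Product: 8 (S)-N-[(1R)-1-[2,6-bis(benzyloxy)-4-(methoxymethoxy)phenyl]-5-chloropentyl]-2-methylpropane-2-sulfinamide, via 4-chlorobutylmagnesium bromide 7 (not isolated)
Conditions: 6, Mg, THF; then 5, CH2Cl2, −48 °C → rt; aq. NH4Cl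
Reagents that add atoms: none
Why: Grignard 1,2-addition to an N-tert-butanesulfinyl aldimine in a non-coordinating solvent through the six-membered chair transition state with magnesium on the sulfinyl oxygen; the (S)-sulfur should direct the alkyl group to the face that gives the (R)-carbinamine, and the minor diastereomer can be removed by chromatography at this stage.

Step 5
Reactants: 8 (S)-N-[(1R)-1-[2,6-bis(benzyloxy)-4-(methoxymethoxy)phenyl]-5-chloropentyl]-2-methylpropane-2-sulfinamide
Product: 9 (2R)-2-[2,6-bis(benzyloxy)-4-(methoxymethoxy)phenyl]-1-[(S)-tert-butylsulfinyl]piperidine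
Conditions: NaH, DMF, 0 °C → rt
Reagents that add atoms: none
Why: Intramolecular N-alkylation (6-exo-tet SN2) of the sulfinamide anion by the primary chloride closes the piperidine without touching the stereocenter.

Step 6
Reactants: 9 (2R)-2-[2,6-bis(benzyloxy)-4-(methoxymethoxy)phenyl]-1-[(S)-tert-butylsulfinyl]piperidine
Product: 10 3,5-bis(benzyloxy)-4-[(2R)-piperidin-2-yl]phenol
Conditions: HCl (4 M in dioxane), MeOH, 0 → 40 °C; then aq. NaHCO3
Reagents that add atoms: none
Why: Acid methanolysis of the N–S bond and of the MOM acetal should free the secondary amine and the one phenol that becomes O1, while the benzyl ethers stay; time and temperature are kept low because the electron-rich benzylic C–N bond is acid-sensitive.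

Step 7
Reactants: 10 3,5-bis(benzyloxy)-4-[(2R)-piperidin-2-yl]phenol
Product: 11 3,5-bis(benzyloxy)-4-[(2R)-1-methylpiperidin-2-yl]phenol
Conditions: aq. CH2O (1.2 equiv), NaBH(OAc)3, ClCH2CH2Cl, 0 °C → rt
Reagents that add atoms: formaldehyde, C=O
Why: Reductive amination with NaBH(OAc)3 methylates nitrogen; the iminium ion should be reduced faster than formaldehyde attacks the phenol ring, and both positions ortho to the benzylic carbon are blocked against Pictet–Spengler closure.

Step 8
Reactants: 12 methyl 2-[4-(benzyloxy)phenyl]acetate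
Product: 14 methyl 2-[4-(benzyloxy)phenyl]-2-bromoacetate (racemic), via lithium ester enolate 13 (not isolated)
Conditions: LiN(SiMe3)2, THF, −78 °C; then NBS, −78 °C; aq. NH4Cl
Reagents that add atoms: N-bromosuccinimide, O=C1CCC(=O)N1Br
Why: Electrophilic α-bromination of the ester enolate installs the leaving group without radical conditions, which would attack the benzyl ether CH2.

Step 9
Reactants: 11 3,5-bis(benzyloxy)-4-[(2R)-1-methylpiperidin-2-yl]phenol, 14 methyl 2-[4-(benzyloxy)phenyl]-2-bromoacetate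
Product: 15 methyl 2-[4-(benzyloxy)phenyl]-2-{3,5-bis(benzyloxy)-4-[(2R)-1-methylpiperidin-2-yl]phenoxy}acetate (both epimers at the acetate carbon)
Conditions: Cs2CO3, MeCN, rt
Reagents that add atoms: none
Why: Williamson SN2 displacement of the activated secondary bromide by the caesium phenoxide forms the future O1–C2 bond; the new α-stereocenter does not matter because it is planarized in step 11.

Step 10
Reactants: 15 methyl 2-[4-(benzyloxy)phenyl]-2-{3,5-bis(benzyloxy)-4-[(2R)-1-methylpiperidin-2-yl]phenoxy}acetate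
Product: 16 2-[4-(benzyloxy)phenyl]-2-{3,5-bis(benzyloxy)-4-[(2R)-1-methylpiperidin-2-yl]phenoxy}acetic acid
Conditions: LiOH·H2O, THF/MeOH/H2O, rt; then AcOH to pH 6
Reagents that add atoms: lithium hydroxide, [Li+].[OH-]
Why: Saponification of the methyl ester gives the acid needed for the ring acylation.

Step 11
Reactants: 16 2-[4-(benzyloxy)phenyl]-2-{3,5-bis(benzyloxy)-4-[(2R)-1-methylpiperidin-2-yl]phenoxy}acetic acid
Product: 19 {[4,6-bis(benzyloxy)-2-[4-(benzyloxy)phenyl]-5-[(2R)-1-methylpiperidin-2-yl]-1-benzofuran-3-yl]oxy}(tert-butyl)dimethylsilane, via mixed trifluoroacetic anhydride 17 (not isolated), via 2-arylbenzofuran-3(2H)-one 18 (not isolated)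
Conditions: (CF3CO)2O, CH2Cl2, 0 °C; evaporate; then TBSOTf, Et3N, CH2Cl2, 0 °C
Reagents that add atoms: tert-butyldimethylsilyl trifluoromethanesulfonate, CC(C)(C)[Si](C)(C)OS(=O)(=O)C(F)(F)F
Why: Intramolecular Friedel–Crafts acylation of the mixed anhydride at either of the two equivalent positions ortho to the ether oxygen forms the C4–C4a bond, and O-silylation of the enolizable, air-sensitive 2-arylbenzofuranone then gives the aromatic benzofuran silyl enol ether.

Step 12
Reactants: 19 {[4,6-bis(benzyloxy)-2-[4-(benzyloxy)phenyl]-5-[(2R)-1-methylpiperidin-2-yl]-1-benzofuran-3-yl]oxy}(tert-butyl)dimethylsilane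
Product: 20 {[(1aR,6bR)-4,6-bis(benzyloxy)-1a-[4-(benzyloxy)phenyl]-5-[(2R)-1-methylpiperidin-2-yl]-1,1a-dihydro-6bH-cyclopropa[b][1]benzofuran-6b-yl]oxy}(tert-butyl)dimethylsilane
Conditions: Et2Zn, CH2I2, N-Boc-Val-Pro-OMe (L,L or D,D; the enantiomer giving the (1aR,6bR) product), CH2Cl2, −40 → 0 °C
Reagents that add atoms: diiodomethane, ICI
Why: Proposed new method: Simmons–Smith-type transfer of CH2 from a dipeptide-bound (iodomethyl)zinc carbenoid to the C2=C3 bond of the 3-siloxybenzofuran, which carries oxygen on both carbons and is only weakly aromatic and so should act as the nucleophilic alkene the electrophilic carbenoid needs; the closest known reaction is the dipeptide-mediated asymmetric Simmons–Smith cyclopropanation of aryl-substituted silyl enol ethers, extended here to a tetrasubstituted heteroaromatic enol ether, and the two new stereocenters (necessarily cis at the ring fusion) are set by the chiral ligand on zinc.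

Step 13
Reactants: 20 {[(1aR,6bR)-4,6-bis(benzyloxy)-1a-[4-(benzyloxy)phenyl]-5-[(2R)-1-methylpiperidin-2-yl]-1,1a-dihydro-6bH-cyclopropa[b][1]benzofuran-6b-yl]oxy}(tert-butyl)dimethylsilane
Product: 22 (2S)-5,7-bis(benzyloxy)-2-[4-(benzyloxy)phenyl]-6-[(2R)-1-methylpiperidin-2-yl]-2,3-dihydro-4H-chromen-4-one, via tetrabutylammonium cyclopropanolate 21 (not isolated)
Conditions: Bu4NF, MeOH/THF, −78 → −30 °C; then AcOH
Reagents that add atoms: none
Why: Proposed new method: fluoride removes the silyl group, and in the cyclopropanolate 21 the oxygen lone pair forms the carbonyl while the ring-fusion bond C6b–C1a breaks and a proton from methanol is delivered to C1a from the rear (SE2 homoenolate protonation), so that the five-membered ring O2–C1a–C6b–C6a–C2a takes in the former cyclopropane CH2 and becomes the six-membered ring C. The closest known reactions are the base-induced opening of 2-arylcyclopropanols to β-aryl ketones, which runs with inversion at the benzylic carbon, and the one-carbon ring enlargement of cyclic ketones through their siloxycyclopropanes. No ring is closed by bond formation: the six-membered ring arises by scission of the bond shared by the three- and five-membered rings. The new stereocenter C2 is controlled by the configuration of C1a in 20, backside protonation turning (1aR) into (2S). The step needs cleavage of the fusion bond and not of the C6b–CH2 bond, which the benzylic, oxygen-substituted character of the developing carbanion at C1a and the relief of bicyclic strain should secure; it also needs the product to escape retro-oxa-Michael opening, which low temperature, a protic medium and the acetic acid quench are meant to secure.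

Step 14
Reactants: 22 (2S)-5,7-bis(benzyloxy)-2-[4-(benzyloxy)phenyl]-6-[(2R)-1-methylpiperidin-2-yl]-2,3-dihydro-4H-chromen-4-one
Product: 23 (2S)-5,7-dihydroxy-2-(4-hydroxyphenyl)-6-[(2R)-1-methylpiperidin-2-yl]-2,3-dihydro-4H-chromen-4-one
Conditions: H2 (1 atm), Pd/C (10 wt% Pd on carbon), EtOAc/MeOH, rt
Reagents that add atoms: none
Why: Hydrogenolysis of the three benzyl ethers under neutral conditions should leave the base-sensitive C2 center, the aryl ketone and the benzylic C–N and C2–O1 bonds untouched.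

**Compound list**

1 | 2,4,6-trihydroxybenzaldehyde | O=Cc1c(O)cc(O)cc1O | starting material
2 | 2,6-dihydroxy-4-(methoxymethoxy)benzaldehyde | O=Cc1c(O)cc(OCOC)cc1O | intermediate
3 | 2,6-bis(benzyloxy)-4-(methoxymethoxy)benzaldehyde | O=Cc1c(OCc2ccccc2)cc(OCOC)cc1OCc1ccccc1 | intermediate
4 | (S)-2-methylpropane-2-sulfinamide | CC(C)(C)[S@](=O)N | starting material
5 | (S)-N-[(E)-[2,6-bis(benzyloxy)-4-(methoxymethoxy)phenyl]methylidene]-2-methylpropane-2-sulfinamide | CC(C)(C)[S@](=O)/N=C/c1c(OCc2ccccc2)cc(OCOC)cc1OCc1ccccc1 | intermediate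
6 | 1-bromo-4-chlorobutane | ClCCCCBr | starting material
7 | 4-chlorobutylmagnesium bromide | ClCCCC[Mg]Br | intermediate
8 | (S)-N-[(1R)-1-[2,6-bis(benzyloxy)-4-(methoxymethoxy)phenyl]-5-chloropentyl]-2-methylpropane-2-sulfinamide | CC(C)(C)[S@](=O)N[C@H](CCCCCl)c1c(OCc2ccccc2)cc(OCOC)cc1OCc1ccccc1 | intermediate
9 | (2R)-2-[2,6-bis(benzyloxy)-4-(methoxymethoxy)phenyl]-1-[(S)-tert-butylsulfinyl]piperidine | CC(C)(C)[S@](=O)N1CCCC[C@@H]1c1c(OCc2ccccc2)cc(OCOC)cc1OCc1ccccc1 | intermediate
10 | 3,5-bis(benzyloxy)-4-[(2R)-piperidin-2-yl]phenol | N1CCCC[C@@H]1c1c(OCc2ccccc2)cc(O)cc1OCc1ccccc1 | intermediate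
11 | 3,5-bis(benzyloxy)-4-[(2R)-1-methylpiperidin-2-yl]phenol | CN1CCCC[C@@H]1c1c(OCc2ccccc2)cc(O)cc1OCc1ccccc1 | intermediate
12 | methyl 2-[4-(benzyloxy)phenyl]acetate | COC(=O)Cc1ccc(OCc2ccccc2)cc1 | starting material
13 | lithium enolate of methyl 2-[4-(benzyloxy)phenyl]acetate | [Li+].COC([O-])=Cc1ccc(OCc2ccccc2)cc1 | intermediate
14 | methyl 2-[4-(benzyloxy)phenyl]-2-bromoacetate (racemic) | COC(=O)C(Br)c1ccc(OCc2ccccc2)cc1 | intermediate
15 | methyl 2-[4-(benzyloxy)phenyl]-2-{3,5-bis(benzyloxy)-4-[(2R)-1-methylpiperidin-2-yl]phenoxy}acetate (both epimers at the acetate carbon) | CN1CCCC[C@@H]1c1c(OCc2ccccc2)cc(OC(C(=O)OC)c2ccc(OCc3ccccc3)cc2)cc1OCc1ccccc1 | intermediate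
16 | 2-[4-(benzyloxy)phenyl]-2-{3,5-bis(benzyloxy)-4-[(2R)-1-methylpiperidin-2-yl]phenoxy}acetic acid (both epimers) | CN1CCCC[C@@H]1c1c(OCc2ccccc2)cc(OC(C(=O)O)c2ccc(OCc3ccccc3)cc2)cc1OCc1ccccc1 | intermediate
17 | mixed anhydride of 16 with trifluoroacetic acid | CN1CCCC[C@@H]1c1c(OCc2ccccc2)cc(OC(C(=O)OC(=O)C(F)(F)F)c2ccc(OCc3ccccc3)cc2)cc1OCc1ccccc1 | intermediate
18 | 4,6-bis(benzyloxy)-2-[4-(benzyloxy)phenyl]-5-[(2R)-1-methylpiperidin-2-yl]-1-benzofuran-3(2H)-one (both epimers at C2) | CN1CCCC[C@@H]1c1c(OCc2ccccc2)cc2OC(c3ccc(OCc4ccccc4)cc3)C(=O)c2c1OCc1ccccc1 | intermediate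
19 | {[4,6-bis(benzyloxy)-2-[4-(benzyloxy)phenyl]-5-[(2R)-1-methylpiperidin-2-yl]-1-benzofuran-3-yl]oxy}(tert-butyl)dimethylsilane | CN1CCCC[C@@H]1c1c(OCc2ccccc2)cc2oc(-c3ccc(OCc4ccccc4)cc3)c(O[Si](C)(C)C(C)(C)C)c2c1OCc1ccccc1 | intermediate
20 | {[(1aR,6bR)-4,6-bis(benzyloxy)-1a-[4-(benzyloxy)phenyl]-5-[(2R)-1-methylpiperidin-2-yl]-1,1a-dihydro-6bH-cyclopropa[b][1]benzofuran-6b-yl]oxy}(tert-butyl)dimethylsilane | CC(C)(C)[Si](C)(C)O[C@@]12C[C@]1(c1ccc(OCc3ccccc3)cc1)Oc1cc(OCc3ccccc3)c([C@H]3CCCCN3C)c(OCc3ccccc3)c12 | intermediate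
21 | tetrabutylammonium (1aR,6bR)-4,6-bis(benzyloxy)-1a-[4-(benzyloxy)phenyl]-5-[(2R)-1-methylpiperidin-2-yl]-1,1a-dihydro-6bH-cyclopropa[b][1]benzofuran-6b-olate | [O-][C@@]12C[C@]1(c1ccc(OCc3ccccc3)cc1)Oc1cc(OCc3ccccc3)c([C@H]3CCCCN3C)c(OCc3ccccc3)c12.CCCC[N+](CCCC)(CCCC)CCCC | intermediate
22 | (2S)-5,7-bis(benzyloxy)-2-[4-(benzyloxy)phenyl]-6-[(2R)-1-methylpiperidin-2-yl]-2,3-dihydro-4H-chromen-4-one | CN1CCCC[C@@H]1c1c(OCc2ccccc2)cc2c(c1OCc1ccccc1)C(=O)C[C@@H](c1ccc(OCc3ccccc3)cc1)O2 | intermediate
23 | (2S)-5,7-dihydroxy-2-(4-hydroxyphenyl)-6-[(2R)-1-methylpiperidin-2-yl]-2,3-dihydro-4H-chromen-4-one | CN1CCCC[C@@H]1c1c(O)cc2c(c1O)C(=O)C[C@@H](c1ccc(O)cc1)O2 | target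

**Step count**

Total: 14 steps. Longest linear sequence: 13 steps (steps 1–7 and 9–14, from 1); the side branch is step 8.

**Steps most likely to fail**

Step 12 (proposed new method). The carbenoid may add sluggishly to the hindered, tetrasubstituted enol ether bond of the benzofuran, add with poor facial selectivity, or be intercepted by the tertiary amine through ammonium ylide formation. The fallback uses known chemistry, sets out from phenol 11 and comes back at 22. C-Acetylation ortho to the free hydroxyl (Ac2O, BF3·OEt2) would give the acetophenone F1. Condensation with N,N-dimethylformamide dimethyl acetal would give the enaminone F2, and acid-induced cyclization (HCl, CH2Cl2) the chromone F3, whose single free ortho hydroxyl again fixes the regiochemistry. A Pd(OCOCF3)2/t-BuPyOx-catalysed asymmetric conjugate addition of 4-(benzyloxy)phenylboronic acid (ligand enantiomer chosen for the 2S face, the amine held as its trifluoroacetate) would then give 22 directly.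

Step 13 (proposed new method). Stereochemical fidelity may be lost if the benzylic carbanion becomes free before it is protonated, the other cyclopropane bond may be cleaved, or the product may open to the chalcone under base and reclose. The fallback uses known chemistry, sets out from 20 (for which a racemic cyclopropane would do) and comes back at 22. FeCl3 in DMF would open the siloxycyclopropane by one-electron oxidation at the fusion bond to the 2-chloro ketone F4, which loses HCl with NaOAc to give the flavone F5. Asymmetric hydrogenation with [Ru(cod)(2-methylallyl)2] and a chiral N-heterocyclic carbene ligand would give the (2S)-flavan-4-ol F6, and Dess–Martin oxidation would return the ketone 22.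

Step 11. The acylium equivalent, flanked by an aryloxy and an electron-rich aryl group, may lose CO instead of cyclizing, and the acid may strip benzyl groups or open the electron-rich benzylic amine. The fallback sets out from phenol 11 and comes back at 18, which is silylated to 19 as in step 11. Houben–Hoesch acylation with 2-[4-(benzyloxy)phenyl]acetonitrile (HCl, ZnCl2, Et2O) would give the ketiminium chloride F7, hydrolysed in warm water to the 2-hydroxydeoxybenzoin F8. Bromination of the benzylic CH2 (PhNMe3Br3, THF) would give the α-bromo ketone F9, and K2CO3 in acetone would close the furanone ring by O-alkylation, so the C–C bond to ring A is made before the ring oxygen is attached.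

**Further compounds**

F1 | step 12 | 1-{4,6-bis(benzyloxy)-2-hydroxy-5-[(2R)-1-methylpiperidin-2-yl]phenyl}ethan-1-one | CC(=O)c1c(O)cc(OCc2ccccc2)c([C@H]2CCCCN2C)c1OCc1ccccc1
F2 | step 12 | (E)-1-{4,6-bis(benzyloxy)-2-hydroxy-5-[(2R)-1-methylpiperidin-2-yl]phenyl}-3-(dimethylamino)prop-2-en-1-one | CN(C)/C=C/C(=O)c1c(O)cc(OCc2ccccc2)c([C@H]2CCCCN2C)c1OCc1ccccc1
F3 | step 12 | 5,7-bis(benzyloxy)-6-[(2R)-1-methylpiperidin-2-yl]-4H-chromen-4-one | CN1CCCC[C@@H]1c1c(OCc2ccccc2)cc2occc(=O)c2c1OCc1ccccc1
F4 | step 13 | 5,7-bis(benzyloxy)-2-[4-(benzyloxy)phenyl]-2-chloro-6-[(2R)-1-methylpiperidin-2-yl]-2,3-dihydro-4H-chromen-4-one | CN1CCCC[C@@H]1c1c(OCc2ccccc2)cc2c(c1OCc1ccccc1)C(=O)CC(Cl)(c1ccc(OCc3ccccc3)cc1)O2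
F5 | step 13 | 5,7-bis(benzyloxy)-2-[4-(benzyloxy)phenyl]-6-[(2R)-1-methylpiperidin-2-yl]-4H-chromen-4-one | CN1CCCC[C@@H]1c1c(OCc2ccccc2)cc2oc(-c3ccc(OCc4ccccc4)cc3)cc(=O)c2c1OCc1ccccc1
F6 | step 13 | (2S)-5,7-bis(benzyloxy)-2-[4-(benzyloxy)phenyl]-6-[(2R)-1-methylpiperidin-2-yl]-3,4-dihydro-2H-chromen-4-ol | CN1CCCC[C@@H]1c1c(OCc2ccccc2)cc2c(c1OCc1ccccc1)C(O)C[C@@H](c1ccc(OCc3ccccc3)cc1)O2
F7 | step 11 | 2-[4-(benzyloxy)phenyl]-1-{4,6-bis(benzyloxy)-2-hydroxy-5-[(2R)-1-methylpiperidin-2-yl]phenyl}ethan-1-iminium chloride | [Cl-].[NH2+]=C(Cc1ccc(OCc2ccccc2)cc1)c1c(O)cc(OCc2ccccc2)c([C@H]2CCCCN2C)c1OCc1ccccc1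
F8 | step 11 | 2-[4-(benzyloxy)phenyl]-1-{4,6-bis(benzyloxy)-2-hydroxy-5-[(2R)-1-methylpiperidin-2-yl]phenyl}ethan-1-one | O=C(Cc1ccc(OCc2ccccc2)cc1)c1c(O)cc(OCc2ccccc2)c([C@H]2CCCCN2C)c1OCc1ccccc1
F9 | step 11 | 2-[4-(benzyloxy)phenyl]-1-{4,6-bis(benzyloxy)-2-hydroxy-5-[(2R)-1-methylpiperidin-2-yl]phenyl}-2-bromoethan-1-one | O=C(C(Br)c1ccc(OCc2ccccc2)cc1)c1c(O)cc(OCc2ccccc2)c([C@H]2CCCCN2C)c1OCc1ccccc1
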